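**Plan**

- Labels: ring D is the central fused ring (C9b carries the C8b methylene; C10b and C14b carry C8a and C8c; C11b and C13b carry the furan oxygens; C12b–H). Ring B is the bridged dioxygenated ring (C9a on C8a, C10a on C7b, oxygens on C11a and C13a). Rings A, C and E are the aryl groups on C7a, C7b and C7c; C8c carries a 3,5-dioxygenated phenyl group.
- Cuts, in retrosynthetic order: nine O–CH3 bonds; C7b–ring C (arene onto the C7b cation); O–C7c, C7c–C8c and the C8c–aryl bond (second dihydrofuran); C8b–C9b (seven-membered ring); O–C7a, C7a–C8a and C8a–C9a (first dihydrofuran).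
- Forward: the first dihydrofuran is annulated onto a phloroglucinol-level ring D, the seven-membered ring is then closed between C9b and C8b, the second dihydrofuran follows, and ring C is attached to C7b last.
- Feature that makes the ring closure possible: C9b is meta to both oxygens of ring D and flanked by C10b and C14b, so no electrophile reaches it, but it can be carried as a third phenolic oxygen (2,6-dihydroxy-4-methoxybenzaldehyde). That oxygen first directs formylation to C14b and then, as its triflate, accepts the vinyl group waiting on C10a of ring B.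
- Stereochemistry: C7a/C8a and C7c/C8c come from the two enantiomers of a twofold-symmetric sulfide in trans-selective ylide annulations (the two dihydrofurans are locally mirror images, so opposite reagents are needed). C7b comes from attack of ring C on the face of the folded tricycle that carries H8a.

Key step: step 7

Remark: both enantiomers of trans-2,5-dimethylthiolane are taken as purchasable (each is otherwise two steps from the corresponding commercial hexane-2,5-diol via the bis-mesylate and Na2S). The sense of induction in steps 4 and 11 is assigned by analogy with benzylidene transfer from these sulfides to aldehydes; should it prove opposite, the two sulfides are exchanged.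

**Route**

Step 1
Reactants: 1 2-bromo-4,6-dimethoxybenzaldehyde
Product: 2 1-bromo-2-ethenyl-3,5-dimethoxybenzene
Conditions: Ph3PCH3Br, KOtBu, THF, 0 °C to rt
Reagents that add atoms: methyltriphenylphosphonium bromide, C[P+](c1ccccc1)(c1ccccc1)c1ccccc1.[Br-]
Why: Wittig methylenation; the non-stabilised ylide converts the hindered, non-enolisable aryl aldehyde into the styrene without touching the aryl bromide.

Step 2
Reactants: 3 2,6-dihydroxy-4-methoxybenzaldehyde
Product: 4 2,6-bis(tert-butoxycarbonyloxy)-4-methoxybenzaldehyde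
Conditions: Boc2O (2.3 equiv), i-Pr2NEt, DMAP (cat.), THF, 0 °C to rt
Reagents that add atoms: di-tert-butyl dicarbonate, CC(C)(C)OC(=O)OC(=O)OC(C)(C)C
Why: DMAP-catalysed carbonate formation at both ortho phenols installs the groups that later migrate to the benzylic alkoxide and leave to unveil the o-quinone methide.

Step 3
Reactants: 5 (2R,5R)-2,5-dimethylthiolane; 6 (4-methoxyphenyl)methanol
Product: 7 (2R,5R)-1-(4-methoxybenzyl)-2,5-dimethylthiolan-1-ium tetrafluoroborate
Conditions: HBF4·OEt2, CH2Cl2, 0 °C to rt
Reagents that add atoms: tetrafluoroboric acid diethyl etherate, F[B-](F)(F)F.[H+]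
Why: SN1-type sulfonium salt formation, the sulfide capturing the 4-methoxybenzyl cation released from the alcohol by the acid; the twofold axis of the sulfide keeps sulfur non-stereogenic, so a single salt results.

Step 4
Reactants: 2 1-bromo-2-ethenyl-3,5-dimethoxybenzene; 4 2,6-bis(tert-butoxycarbonyloxy)-4-methoxybenzaldehyde; 7 (2R,5R)-1-(4-methoxybenzyl)-2,5-dimethylthiolan-1-ium tetrafluoroborate
Product: 12 (2R,3R)-3-(2-ethenyl-3,5-dimethoxyphenyl)-6-methoxy-2-(4-methoxyphenyl)-2,3-dihydro-1-benzofuran-4-ol, via aryl Grignard reagent 8 (not isolated), via sulfonium benzylide 9 (not isolated), via ortho-quinone methide 10 (not isolated), via aryl tert-butyl carbonate 11 (not isolated)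
Conditions: 2, Mg, LiCl, THF, rt; add to 4, THF, −78 °C; then 9 [from 7, LiN(SiMe3)2, THF, −78 °C], −78 to 0 °C; then NaOH, MeOH/H2O, rt
Reagents that add atoms: none
Why: Proposed new method: addition of 8 to the aldehyde gives a benzylic alkoxide that takes over one carbonate group and expels tert-butyl carbonate to unveil o-quinone methide 10 (an established anionic generation), the chiral benzylide 9 adds to the exocyclic carbon C8a and the phenoxide displaces the sulfide at C7a with inversion, a [4+1] annulation whose achiral parent (o-quinone methides with sulfonium ylides, trans products) and whose chirality source (benzylidene transfer from 2,5-dimethylthiolanium ylides to aldehydes) are both known but have not been combined; the ylide face fixed by the twofold-symmetric sulfide should set C7a (R) and the trans-selective closure should relay it to C8a (R), the centre that persists, after which hydroxide cleaves the remaining carbonate.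

Step 5
Reactants: 12 (2R,3R)-3-(2-ethenyl-3,5-dimethoxyphenyl)-6-methoxy-2-(4-methoxyphenyl)-2,3-dihydro-1-benzofuran-4-ol
Product: 13 (2R,3R)-3-(2-ethenyl-3,5-dimethoxyphenyl)-4-hydroxy-6-methoxy-2-(4-methoxyphenyl)-2,3-dihydro-1-benzofuran-5-carbaldehyde
Conditions: MgCl2, Et3N, (CH2O)n, MeCN, reflux
Reagents that add atoms: paraformaldehyde (formaldehyde), C=O
Why: Casnati–Skattebøl ortho-formylation; the magnesium phenoxide at O9b delivers formaldehyde only to an ortho carbon, and C14b is the single free ortho position (C10b is substituted, C12b is para).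

Step 6
Reactants: 13 (2R,3R)-3-(2-ethenyl-3,5-dimethoxyphenyl)-4-hydroxy-6-methoxy-2-(4-methoxyphenyl)-2,3-dihydro-1-benzofuran-5-carbaldehyde
Product: 14 (2R,3R)-3-(2-ethenyl-3,5-dimethoxyphenyl)-5-formyl-6-methoxy-2-(4-methoxyphenyl)-2,3-dihydro-1-benzofuran-4-yl trifluoromethanesulfonate
Conditions: Tf2O, pyridine, CH2Cl2, 0 °C
Reagents that add atoms: trifluoromethanesulfonic anhydride, O=S(=O)(OS(=O)(=O)C(F)(F)F)C(F)(F)F
Why: O-sulfonylation of the chelated phenol turns the C9b oxygen into the only group in the molecule that can undergo oxidative addition.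

Step 7
Reactants: 14 (2R,3R)-3-(2-ethenyl-3,5-dimethoxyphenyl)-5-formyl-6-methoxy-2-(4-methoxyphenyl)-2,3-dihydro-1-benzofuran-4-yl trifluoromethanesulfonate
Product: 15 (7aR,8aR)-dibenzocycloheptene aldehyde (C7b=C8b alkene in the new seven-membered ring; CHO on C14b; OMe on C13b)
Conditions: Pd(OAc)2 (10 mol%), P(t-Bu)3·HBF4 (20 mol%), Cy2NMe, LiCl, DMA, 100 °C
Reagents that add atoms: none
Why: Mizoroki–Heck cyclization: zerovalent palladium inserts into the C9b–OTf bond (activated by the ortho formyl group), the aryl–palladium adds syn across the vinyl group of ring B with C9b bonding to the terminal carbon C8b, and beta-hydride elimination from C8b gives the C7b=C8b alkene conjugated to both rings. The closest known reaction type is the 7-endo Heck closure of 2-halo-2'-vinyl diaryl amines, ethers and methanes to dibenzo-fused azepines, oxepines and cycloheptenes. The seven-membered ring closes in the 7-endo-trig mode. No stereocenter is created, C7a and C8a are not touched, and the new alkene is the handle from which C7b is set in step 12. The step needs 7-endo over 6-exo closure, which is secured by the neutral chloride pathway with a bulky monophosphine (aryl to the unsubstituted alkene terminus), by the C11a methoxy group that shields the internal alkene carbon, and by the strain of the alternative methylene-dihydroanthracene fused to the furan. Chemoselectivity is not an issue because the C9b triflate is the only carbon–(pseudo)halogen bond left after the bromide of ring B was consumed in step 4.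

Step 8
Reactants: 15 (7aR,8aR)-dibenzocycloheptene aldehyde
Product: 16 (7aR,8aR)-C13b phenol of 15
Conditions: MgI2·OEt2, toluene, 80 °C; aq. NH4Cl
Reagents that add atoms: none
Why: Chelation-controlled demethylation; MgI2 binds the formyl oxygen and the adjacent C13b methoxy oxygen and iodide removes that methyl group by SN2, while the four other aryl methyl ethers lack an ortho carbonyl.

Step 9
Reactants: 16 (7aR,8aR)-C13b phenol
Product: 17 (7aR,8aR)-C13b tert-butyl carbonate of 16
Conditions: Boc2O, i-Pr2NEt, DMAP (cat.), THF, rt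
Reagents that add atoms: di-tert-butyl dicarbonate, CC(C)(C)OC(=O)OC(=O)OC(C)(C)C
Why: DMAP-catalysed carbonate formation at the freed O13b re-creates the o-Boc-salicylaldehyde motif used in step 4.

Step 10
Reactants: 18 (2S,5S)-2,5-dimethylthiolane; 19 (2,4-dimethoxyphenyl)methanol
Product: 20 (2S,5S)-1-(2,4-dimethoxybenzyl)-2,5-dimethylthiolan-1-ium tetrafluoroborate
Conditions: HBF4·OEt2, CH2Cl2, −20 °C
Reagents that add atoms: tetrafluoroboric acid diethyl etherate, F[B-](F)(F)F.[H+]
Why: Same acid-promoted SN1-type sulfonium salt formation as step 3, with the enantiomeric sulfide and the more easily ionised benzylic alcohol, hence the lower temperature.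

Step 11
Reactants: 17 (7aR,8aR)-C13b tert-butyl carbonate; 20 (2S,5S)-1-(2,4-dimethoxybenzyl)-2,5-dimethylthiolan-1-ium tetrafluoroborate; 21 (3,5-dimethoxyphenyl)magnesium chloride
Product: 24 (7aR,8aR,7cS,8cS)-hepta-O-methyl bis-dihydrofuran alkene, via sulfonium benzylide 22 (not isolated), via ortho-quinone methide 23 (not isolated)
Conditions: 21, THF, −78 °C; then 22 [from 20, LiN(SiMe3)2, THF, −78 °C], −78 to 0 °C
Reagents that add atoms: none
Why: Proposed new method: same sequence and same precedents as step 4 (aryl Grignard addition to the aldehyde, carbonate transfer and loss to give o-quinone methide 23, conjugate addition of the chiral benzylide 22 at C8c, closure of O13b onto C7c with inversion and loss of the sulfide); the (2S,5S) sulfide is expected to impose the mirror-image local sense, C7c (S) and trans C8c (S), by reagent control over the remote stereocenters.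

Step 12
Reactants: 24 (7aR,8aR,7cS,8cS)-hepta-O-methyl bis-dihydrofuran alkene; 25 1,3-dimethoxybenzene
Product: 26 (7aR,8aR,7bR,7cS,8cS)-nona-O-methyl ether of the target
Conditions: 25 (20 equiv), TfOH (5 mol%), (CF3)2CHOH/CH2Cl2, −20 to 0 °C
Reagents that add atoms: none
Why: Brønsted-acid-catalysed Friedel–Crafts hydroarylation of a donor-substituted styrene; protonation at C8b gives the C7b cation stabilised by the C11a (ortho) and C13a (para) methoxy groups rather than a C8b cation on ring D, and 1,3-dimethoxybenzene should attack through its 4-position on the face of the folded seven-membered ring that carries H8a, away from the C7a arm of the first dihydrofuran, which sets C7b (R).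

Step 13
Reactants: 26 (7aR,8aR,7bR,7cS,8cS)-nona-O-methyl ether of the target
Product: 27 CNP0283541.1
Conditions: BBr3 (excess), CH2Cl2, −78 °C to rt; MeOH, then H2O
Reagents that add atoms: none
Why: Lewis-acid ether cleavage, the usual global deprotection of per-O-methyl stilbene oligomers; the trans-dihydrofurans should keep their configuration because any C7–O ionisation recloses to the trans isomer.

**Compound list**

1 | 2-bromo-4,6-dimethoxybenzaldehyde | COc1cc(OC)c(C=O)c(Br)c1 | starting material
2 | 1-bromo-2-ethenyl-3,5-dimethoxybenzene | COc1cc(OC)c(C=C)c(Br)c1 | intermediate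
3 | 2,6-dihydroxy-4-methoxybenzaldehyde | COc1cc(O)c(C=O)c(O)c1 | starting material
4 | 2,6-bis(tert-butoxycarbonyloxy)-4-methoxybenzaldehyde | COc1cc(OC(=O)OC(C)(C)C)c(C=O)c(OC(=O)OC(C)(C)C)c1 | intermediate
5 | (2R,5R)-2,5-dimethylthiolane | C[C@@H]1CC[C@@H](C)S1 | starting material
6 | (4-methoxyphenyl)methanol | COc1ccc(CO)cc1 | starting material
7 | (2R,5R)-1-(4-methoxybenzyl)-2,5-dimethylthiolan-1-ium tetrafluoroborate | C[C@@H]1CC[C@@H](C)[S+]1Cc1ccc(OC)cc1.F[B-](F)(F)F | intermediate
8 | (2-ethenyl-3,5-dimethoxyphenyl)magnesium bromide | COc1cc(OC)c(C=C)c([Mg]Br)c1 | intermediate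
9 | 4-methoxybenzylide of salt 7 (sulfonium ylide) | C[C@@H]1CC[C@@H](C)[S+]1[CH-]c1ccc(OC)cc1 | intermediate
10 | tert-butyl 6-[(2-ethenyl-3,5-dimethoxyphenyl)methylidene]-3-methoxy-5-oxocyclohexa-1,3-dien-1-yl carbonate (o-quinone methide) | COC1=CC(=O)C(=Cc2cc(OC)cc(OC)c2C=C)C(OC(=O)OC(C)(C)C)=C1 | intermediate
11 | tert-butyl (2R,3R)-3-(2-ethenyl-3,5-dimethoxyphenyl)-6-methoxy-2-(4-methoxyphenyl)-2,3-dihydro-1-benzofuran-4-yl carbonate | COc1ccc([C@@H]2Oc3cc(OC)cc(OC(=O)OC(C)(C)C)c3[C@H]2c2cc(OC)cc(OC)c2C=C)cc1 | intermediate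
12 | (2R,3R)-3-(2-ethenyl-3,5-dimethoxyphenyl)-6-methoxy-2-(4-methoxyphenyl)-2,3-dihydro-1-benzofuran-4-ol | COc1ccc([C@@H]2Oc3cc(OC)cc(O)c3[C@H]2c2cc(OC)cc(OC)c2C=C)cc1 | intermediate
13 | (2R,3R)-3-(2-ethenyl-3,5-dimethoxyphenyl)-4-hydroxy-6-methoxy-2-(4-methoxyphenyl)-2,3-dihydro-1-benzofuran-5-carbaldehyde | COc1ccc([C@@H]2Oc3cc(OC)c(C=O)c(O)c3[C@H]2c2cc(OC)cc(OC)c2C=C)cc1 | intermediate
14 | (2R,3R)-3-(2-ethenyl-3,5-dimethoxyphenyl)-5-formyl-6-methoxy-2-(4-methoxyphenyl)-2,3-dihydro-1-benzofuran-4-yl trifluoromethanesulfonate | COc1ccc([C@@H]2Oc3cc(OC)c(C=O)c(OS(=O)(=O)C(F)(F)F)c3[C@H]2c2cc(OC)cc(OC)c2C=C)cc1 | intermediate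
15 | (7aR,8aR)-dibenzocycloheptene aldehyde: trans-2-(4-methoxyphenyl)dihydrofuran fused at C10b–C11b; C8a shared by furan and seven-membered ring; C7b=C8b alkene between C10a and C9b; CHO on C14b; OMe on C13b, C11a, C13a | COc1ccc([C@@H]2Oc3cc(OC)c(C=O)c4c3[C@H]2c2cc(OC)cc(OC)c2C=C4)cc1 | intermediate
16 | (7aR,8aR)-C13b phenol of 15 | COc1ccc([C@@H]2Oc3cc(O)c(C=O)c4c3[C@H]2c2cc(OC)cc(OC)c2C=C4)cc1 | intermediate
17 | (7aR,8aR)-C13b tert-butyl carbonate of 16 | COc1ccc([C@@H]2Oc3cc(OC(=O)OC(C)(C)C)c(C=O)c4c3[C@H]2c2cc(OC)cc(OC)c2C=C4)cc1 | intermediate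
18 | (2S,5S)-2,5-dimethylthiolane | C[C@H]1CC[C@H](C)S1 | starting material
19 | (2,4-dimethoxyphenyl)methanol | COc1ccc(CO)c(OC)c1 | starting material
20 | (2S,5S)-1-(2,4-dimethoxybenzyl)-2,5-dimethylthiolan-1-ium tetrafluoroborate | C[C@H]1CC[C@H](C)[S+]1Cc1ccc(OC)cc1OC.F[B-](F)(F)F | intermediate
21 | (3,5-dimethoxyphenyl)magnesium chloride | COc1cc(OC)cc([Mg]Cl)c1 | starting material
22 | 2,4-dimethoxybenzylide of salt 20 (sulfonium ylide) | C[C@H]1CC[C@H](C)[S+]1[CH-]c1ccc(OC)cc1OC | intermediate
23 | o-quinone methide from 17: C13b carbonyl; C14b=C8c exocyclic alkene bearing the 3,5-dimethoxyphenyl group | COc1ccc([C@@H]2OC3=CC(=O)C(=Cc5cc(OC)cc(OC)c5)C4=C3[C@H]2c2cc(OC)cc(OC)c2C=C4)cc1 | intermediate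
24 | (7aR,8aR,7cS,8cS)-hepta-O-methyl bis-dihydrofuran alkene (both furans in place; C7b=C8b; no ring C) | COc1ccc([C@@H]2Oc3cc4c(c5c3[C@H]2c2cc(OC)cc(OC)c2C=C5)[C@H](c2cc(OC)cc(OC)c2)[C@@H](c2ccc(OC)cc2OC)O4)cc1 | intermediate
25 | 1,3-dimethoxybenzene | COc1cccc(OC)c1 | starting material
26 | (7aR,8aR,7bR,7cS,8cS)-nona-O-methyl ether of the target | COc1ccc([C@@H]2Oc3cc4c(c5c3[C@H]2c2cc(OC)cc(OC)c2[C@@H](c2ccc(OC)cc2OC)C5)[C@H](c2cc(OC)cc(OC)c2)[C@@H](c2ccc(OC)cc2OC)O4)cc1 | intermediate
27 | CNP0283541.1 (7aR,8aR,7bR,7cS,8cS) | Oc1ccc([C@@H]2Oc3cc4c(c5c3[C@H]2c2cc(O)cc(O)c2[C@@H](c2ccc(O)cc2O)C5)[C@H](c2cc(O)cc(O)c2)[C@@H](c2ccc(O)cc2O)O4)cc1 | target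

**Count and risks**

Total steps: 13. Longest linear sequence: 10 (steps 1, 4, 5, 6, 7, 8, 9, 11, 12, 13).

Steps most likely to fail:

1. Step 4 (Proposed new method). The relay of chirality from the sulfide to C8a may be incomplete, because the ylide may not discriminate between the two faces of the o-quinone methide; the o-quinone methide may also be captured by the neighbouring vinyl group. Fallback: setting out from 2 and 4, the same Grignard and o-quinone-methide sequence is run with the achiral salt (4-methoxybenzyl)dimethylsulfonium tetrafluoroborate F1, made from 6, dimethyl sulfide and HBF4·OEt2. Its ylide, dimethylsulfonium 4-methoxybenzylide F2, adds without chiral bias; the base-mediated annulation of o-quinone methides with achiral sulfonium ylides is established chemistry. The racemic carbonate (11 together with its enantiomer, the (2S,3S) carbonate F3) is cleaved with NaOH. The racemic phenol (12 together with its enantiomer, the (2S,3S) phenol F4) is resolved by preparative chromatography on a cellulose-carbamate chiral stationary phase. The route is rejoined at 12.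

2. Step 11 (Proposed new method). The chiral ylide may be mismatched with the existing stereocenters, or the very electron-rich benzylic sulfonium salt may ionise before it is deprotonated. Fallback: setting out from 17 and 21, o-quinone methide 23 is generated as before and trapped with the achiral ylide dimethylsulfonium 2,4-dimethoxybenzylide F6. This ylide is formed at −78 °C from (2,4-dimethoxybenzyl)dimethylsulfonium tetrafluoroborate F5, itself made from 19, dimethyl sulfide and HBF4·OEt2. Substrate control alone then gives 24 and its trans diastereomer, the (7cR,8cR) isomer F7, which are separated on silica. The route is rejoined at 24.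

3. Step 12. The acid may open the C7c–O bond, the 3,5-dimethoxyphenyl group on C8c may capture the C7b cation intramolecularly in competition with the external arene, or facial selectivity at C7b may be low. Fallback: setting out from 24, oxymercuration–demercuration (Hg(OAc)2, THF/H2O; then NaBH4, NaOH) places water on the methoxy-stabilised carbon and gives the C7b carbinol F8. F8 is then ionised in (CF3)2CHOH without added acid in the presence of 25, a dehydrative Friedel–Crafts benzylation that needs no alkene protonation; any C7b epimer would be removed by chromatography. The route is rejoined at 26.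

Further compounds
F1 | step 4 | (4-methoxybenzyl)dimethylsulfonium tetrafluoroborate | C[S+](C)Cc1ccc(OC)cc1.F[B-](F)(F)F
F2 | step 4 | dimethylsulfonium 4-methoxybenzylide | C[S+](C)[CH-]c1ccc(OC)cc1
F3 | step 4 | tert-butyl (2S,3S)-3-(2-ethenyl-3,5-dimethoxyphenyl)-6-methoxy-2-(4-methoxyphenyl)-2,3-dihydro-1-benzofuran-4-yl carbonate | COc1ccc([C@H]2Oc3cc(OC)cc(OC(=O)OC(C)(C)C)c3[C@@H]2c2cc(OC)cc(OC)c2C=C)cc1
F4 | step 4 | (2S,3S)-3-(2-ethenyl-3,5-dimethoxyphenyl)-6-methoxy-2-(4-methoxyphenyl)-2,3-dihydro-1-benzofuran-4-ol | COc1ccc([C@H]2Oc3cc(OC)cc(O)c3[C@@H]2c2cc(OC)cc(OC)c2C=C)cc1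
F5 | step 11 | (2,4-dimethoxybenzyl)dimethylsulfonium tetrafluoroborate | C[S+](C)Cc1ccc(OC)cc1OC.F[B-](F)(F)F
F6 | step 11 | dimethylsulfonium 2,4-dimethoxybenzylide | C[S+](C)[CH-]c1ccc(OC)cc1OC
F7 | step 11 | (7aR,8aR,7cR,8cR)-hepta-O-methyl bis-dihydrofuran alkene | COc1ccc([C@@H]2Oc3cc4c(c5c3[C@H]2c2cc(OC)cc(OC)c2C=C5)[C@@H](c2cc(OC)cc(OC)c2)[C@H](c2ccc(OC)cc2OC)O4)cc1
F8 | step 12 | C7b carbinol of 24 (C7b–OH, C8b–H2; both C7b epimers) | COc1ccc([C@@H]2Oc3cc4c(c5c3[C@H]2c2cc(OC)cc(OC)c2C(O)C5)[C@H](c2cc(OC)cc(OC)c2)[C@@H](c2ccc(OC)cc2OC)O4)cc1
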